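Isoangustone A is traced back through its tetrakis-MOM ether to a 2-trimethylsilyl isoflavone, in which silicon stands in for the hydrogen on C2.
Ring C is the only ring to be built, and the plan rests on C4 being an acyl carbon on C4a of ring A with O1 on the neighbouring C8a. A salicylaldehyde therefore supplies C4 and O1, and an aryl silyl alkyne supplies C2 and C3 with ring B on the future C3; the bonds made are C3–C4 and O1–C2.
The salicylaldehyde comes from phloroglucinol: the symmetric bis-MOM phenol is silylated, prenylated between the MOM ethers by directed lithiation, desilylated and ortho-formylated. Both ortho sites are equivalent, so the prenyl group is fixed at the later C6.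
The alkyne comes from 5-bromovanillin by demethylation, MOM protection, Stille prenylation at the C–Br bond and homologation of the aldehyde to the silyl alkyne.
Ring order: rings A and B are bought; ring C closes in the annulation, followed by protodesilylation and acetal removal.

Key step: step 11

Remark: the target has no stereocenter and no E/Z element, so stereochemistry plays no part; MOM = methoxymethyl, prenyl = 3-methylbut-2-en-1-yl, TIPS = tri(propan-2-yl)silyl, Cp* = C5Me5.

Step 1
Reactants: 1 phloroglucinol
Product: 2 3,5-bis(methoxymethoxy)phenol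
Conditions: MOMCl (2.0 equiv), i-Pr2NEt (2.5 equiv), DMF, 0 °C to rt
Reagents that add atoms: chloromethyl methyl ether, COCCl
Why: Williamson-type O-alkylation of the phenols by the oxocarbenium-like chloride; the threefold symmetry of 1 allows only one bis-ether, which should be the main component of the statistical mixture and separable from mono- and tris-ether by chromatography.

Step 2
Reactants: 2 3,5-bis(methoxymethoxy)phenol
Product: 3 [3,5-bis(methoxymethoxy)phenoxy]tri(propan-2-yl)silane
Conditions: i-Pr3SiCl (1.2 equiv), imidazole (2.5 equiv), DMF, rt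
Reagents that add atoms: chlorotri(propan-2-yl)silane, CC(C)[Si](Cl)(C(C)C)C(C)C
Why: Imidazole-mediated silyl ether formation masks the acidic phenol before the organolithium step, and the bulky TIPS ether is a poor director that should neither be attacked by n-BuLi nor migrate.

Step 3
Reactants: 3 [3,5-bis(methoxymethoxy)phenoxy]tri(propan-2-yl)silane; 4 prenyl bromide (1-bromo-3-methylbut-2-ene)
Product: 6 [3,5-bis(methoxymethoxy)-4-(3-methylbut-2-en-1-yl)phenoxy]tri(propan-2-yl)silane, via aryllithium 5 (not isolated)
Conditions: n-BuLi (1.1 equiv), THF, 0 °C; then CuBr·SMe2 (10 mol %), prenyl bromide (1.3 equiv), −40 °C to rt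
Reagents that add atoms: prenyl bromide (4), CC(C)=CCBr
Why: Directed ortho-metalation removes the C–H flanked by the two MOM ethers through double lithium chelation, and copper-catalysed SN2 allylation of the aryllithium should give the linear prenyl arene.

Step 4
Reactants: 6 [3,5-bis(methoxymethoxy)-4-(3-methylbut-2-en-1-yl)phenoxy]tri(propan-2-yl)silane
Product: 7 3,5-bis(methoxymethoxy)-4-(3-methylbut-2-en-1-yl)phenol
Conditions: Bu4NF (1.1 equiv), AcOH (1.1 equiv), THF, 0 °C
Reagents that add atoms: none
Why: Fluoride-induced cleavage of the aryl silyl ether, buffered with AcOH so that the phenoxide is protonated as it forms, leaves the MOM acetals and the olefin untouched.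

Step 5
Reactants: 7 3,5-bis(methoxymethoxy)-4-(3-methylbut-2-en-1-yl)phenol
Product: 9 2-hydroxy-4,6-bis(methoxymethoxy)-5-(3-methylbut-2-en-1-yl)benzaldehyde, via salicyl alcohol 8 (not isolated)
Conditions: MgCl2 (2 equiv), Et3N (4 equiv), (CH2O)n (6 equiv), MeCN, 80 °C; aq. NH4Cl work-up
Reagents that add atoms: paraformaldehyde (source of formaldehyde), C=O
Why: Casnati–Skattebøl ortho-formylation, in which the magnesium phenoxide delivers formaldehyde to the ortho carbon and a second formaldehyde oxidises the benzylic alkoxide by hydride transfer; the two ortho positions of 7 are equivalent, so a single salicylaldehyde with the prenyl group para to the free OH should form.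

Step 6
Reactants: 10 5-bromovanillin
Product: 11 3-bromo-4,5-dihydroxybenzaldehyde
Conditions: AlCl3 (1.1 equiv), pyridine (4.4 equiv), CH2Cl2, reflux; then aq. HCl
Reagents that add atoms: none
Why: Chelation-assisted demethylation, in which AlCl3 binds the phenol and the neighbouring methyl ether as a five-membered chelate and pyridine removes the methyl group by SN2, is selective for a methyl ether ortho to a free phenol and leaves the aldehyde and bromide alone.

Step 7
Reactants: 11 3-bromo-4,5-dihydroxybenzaldehyde
Product: 12 3-bromo-4,5-bis(methoxymethoxy)benzaldehyde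
Conditions: MOMCl (3 equiv), i-Pr2NEt (4 equiv), CH2Cl2, 0 °C to rt
Reagents that add atoms: chloromethyl methyl ether, COCCl
Why: Double Williamson-type O-alkylation of the catechol gives the bis-acetal that will survive the basic, organometallic and oxidative steps ahead.

Step 8
Reactants: 12 3-bromo-4,5-bis(methoxymethoxy)benzaldehyde; 13 tributyl(3-methylbut-2-en-1-yl)stannane
Product: 14 3,4-bis(methoxymethoxy)-5-(3-methylbut-2-en-1-yl)benzaldehyde
Conditions: Pd(PPh3)4 (5 mol %), stannane 13 (1.3 equiv), DMF (degassed), 100 °C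
Reagents that add atoms: tributyl(3-methylbut-2-en-1-yl)stannane (13), CCCC[Sn](CCCC)(CCCC)CC=C(C)C
Why: Stille cross-coupling (oxidative addition of zerovalent palladium to the aryl bromide, transmetalation from the allylstannane, reductive elimination) should deliver the linear prenyl group and tolerates the free aldehyde and the acetals.

Step 9
Reactants: 14 3,4-bis(methoxymethoxy)-5-(3-methylbut-2-en-1-yl)benzaldehyde
Product: 15 5-ethynyl-1,2-bis(methoxymethoxy)-3-(3-methylbut-2-en-1-yl)benzene
Conditions: dimethyl (1-diazo-2-oxopropyl)phosphonate (1.3 equiv), K2CO3 (2 equiv), MeOH, 0 °C to rt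
Reagents that add atoms: dimethyl (1-diazo-2-oxopropyl)phosphonate, COP(=O)(OC)C(=[N+]=[N-])C(C)=O
Why: Seyferth–Gilbert homologation in the Ohira–Bestmann variant, in which methanolysis frees the diazomethylphosphonate anion, which adds to the aldehyde and loses phosphate and dinitrogen with a 1,2-hydride shift to the terminal alkyne under mild base.

Step 10
Reactants: 15 5-ethynyl-1,2-bis(methoxymethoxy)-3-(3-methylbut-2-en-1-yl)benzene
Product: 17 {[3,4-bis(methoxymethoxy)-5-(3-methylbut-2-en-1-yl)phenyl]ethynyl}trimethylsilane, via lithium acetylide 16 (not isolated)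
Conditions: n-BuLi (1.1 equiv), THF, −78 °C; then Me3SiCl (1.3 equiv), −78 °C to rt
Reagents that add atoms: chlorotrimethylsilane, C[Si](C)(C)Cl
Why: Deprotonation of the terminal alkyne and C-silylation of the acetylide is a standard route to an aryl silyl alkyne.

Step 11
Reactants: 9 2-hydroxy-4,6-bis(methoxymethoxy)-5-(3-methylbut-2-en-1-yl)benzaldehyde; 17 {[3,4-bis(methoxymethoxy)-5-(3-methylbut-2-en-1-yl)phenyl]ethynyl}trimethylsilane
Product: 18 3-[3,4-bis(methoxymethoxy)-5-(3-methylbut-2-en-1-yl)phenyl]-5,7-bis(methoxymethoxy)-6-(3-methylbut-2-en-1-yl)-2-(trimethylsilyl)-4H-chromen-4-one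
Conditions: [Cp*RhCl2]2 (5 mol %), Cu(OAc)2 (2.2 equiv), 17 (1.2 equiv), toluene, 100 °C, argon
Reagents that add atoms: none
Why: Acetate-assisted deprotonation binds the phenoxide of 9 to trivalent rhodium and the formyl C–H bond is cleaved to a five-membered acyl rhodacycle; syn insertion of alkyne 17 into the rhodium–acyl bond makes C3–C4, C–O reductive elimination from the seven-membered rhodacycle makes O1–C2, and two equivalents of Cu(OAc)2 return monovalent rhodium to the trivalent state. The closest known reaction type is the rhodium-catalysed oxidative [4+2] annulation of salicylaldehydes with internal alkynes to 2,3-disubstituted chromones. Ring C, the only ring formed, closes as a six-membered ring by this C–O reductive elimination onto the silyl-bearing vinyl carbon. No stereocenter is formed. The step needs the insertion sense that puts the aryl-bearing carbon on the acyl group and the silyl-bearing carbon on rhodium; the bulk of SiMe3, which avoids the short forming C–C bond, and the stabilisation of a carbon–metal bond alpha to silicon should secure it, the same bias that places silicon next to the heteroatom in Larock-type heteroannulations. Site selectivity on ring A is built in because 9 has a single free phenol, and the trisubstituted prenyl olefins and MOM acetals are expected to tolerate the neutral acetate medium; any material that loses silicon from C2 at this stage is simply the product of step 12.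

Step 12
Reactants: 18 the 2-trimethylsilyl isoflavone of step 11
Product: 19 3-[3,4-bis(methoxymethoxy)-5-(3-methylbut-2-en-1-yl)phenyl]-5,7-bis(methoxymethoxy)-6-(3-methylbut-2-en-1-yl)-4H-chromen-4-one
Conditions: Bu4NF (1.2 equiv), AcOH (1.2 equiv), THF, 0 °C to rt
Reagents that add atoms: none
Why: Fluoride-mediated protodesilylation, in which fluoride attacks silicon and the sp2 carbanion at C2, stabilised inductively by O1 and the vinylogous carbonyl, is protonated by AcOH; the buffer keeps the pyranone from opening under base.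

Step 13
Reactants: 19 isoangustone A tetrakis(methoxymethyl) ether
Product: 20 isoangustone A
Conditions: HCl (conc. aq., diluted to about 1 M in MeOH), 40 °C, stopped at full conversion
Reagents that add atoms: none
Why: Acid-catalysed transacetalisation of the four MOM acetals with methanol to dimethoxymethane frees all four phenols under conditions mild enough that the ortho-prenyl phenols are expected not to cyclise.

Compound list
1 | phloroglucinol (benzene-1,3,5-triol) | Oc1cc(O)cc(O)c1 | starting material
2 | 3,5-bis(methoxymethoxy)phenol | COCOc1cc(O)cc(OCOC)c1 | intermediate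
3 | [3,5-bis(methoxymethoxy)phenoxy]tri(propan-2-yl)silane | COCOc1cc(O[Si](C(C)C)(C(C)C)C(C)C)cc(OCOC)c1 | intermediate
4 | prenyl bromide (1-bromo-3-methylbut-2-ene) | CC(C)=CCBr | starting material
5 | {2,6-bis(methoxymethoxy)-4-[tri(propan-2-yl)silyloxy]phenyl}lithium (formed in the flask in step 3) | [Li]c1c(OCOC)cc(O[Si](C(C)C)(C(C)C)C(C)C)cc1OCOC | intermediate
6 | [3,5-bis(methoxymethoxy)-4-(3-methylbut-2-en-1-yl)phenoxy]tri(propan-2-yl)silane | COCOc1cc(O[Si](C(C)C)(C(C)C)C(C)C)cc(OCOC)c1CC=C(C)C | intermediate
7 | 3,5-bis(methoxymethoxy)-4-(3-methylbut-2-en-1-yl)phenol | COCOc1cc(O)cc(OCOC)c1CC=C(C)C | intermediate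
8 | 2-(hydroxymethyl)-3,5-bis(methoxymethoxy)-4-(3-methylbut-2-en-1-yl)phenol (salicyl alcohol, formed in the flask in step 5 as its magnesium salt) | OCc1c(O)cc(OCOC)c(CC=C(C)C)c1OCOC | intermediate
9 | 2-hydroxy-4,6-bis(methoxymethoxy)-5-(3-methylbut-2-en-1-yl)benzaldehyde | O=Cc1c(O)cc(OCOC)c(CC=C(C)C)c1OCOC | intermediate
10 | 5-bromovanillin (3-bromo-4-hydroxy-5-methoxybenzaldehyde) | COc1cc(C=O)cc(Br)c1O | starting material
11 | 3-bromo-4,5-dihydroxybenzaldehyde | O=Cc1cc(O)c(O)c(Br)c1 | intermediate
12 | 3-bromo-4,5-bis(methoxymethoxy)benzaldehyde | O=Cc1cc(OCOC)c(OCOC)c(Br)c1 | intermediate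
13 | tributyl(3-methylbut-2-en-1-yl)stannane | CCCC[Sn](CCCC)(CCCC)CC=C(C)C | starting material
14 | 3,4-bis(methoxymethoxy)-5-(3-methylbut-2-en-1-yl)benzaldehyde | O=Cc1cc(CC=C(C)C)c(OCOC)c(OCOC)c1 | intermediate
15 | 5-ethynyl-1,2-bis(methoxymethoxy)-3-(3-methylbut-2-en-1-yl)benzene | C#Cc1cc(CC=C(C)C)c(OCOC)c(OCOC)c1 | intermediate
16 | lithium acetylide of 15 (formed in the flask in step 10) | [Li]C#Cc1cc(CC=C(C)C)c(OCOC)c(OCOC)c1 | intermediate
17 | {[3,4-bis(methoxymethoxy)-5-(3-methylbut-2-en-1-yl)phenyl]ethynyl}trimethylsilane | C[Si](C)(C)C#Cc1cc(CC=C(C)C)c(OCOC)c(OCOC)c1 | intermediate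
18 | 3-[3,4-bis(methoxymethoxy)-5-(3-methylbut-2-en-1-yl)phenyl]-5,7-bis(methoxymethoxy)-6-(3-methylbut-2-en-1-yl)-2-(trimethylsilyl)-4H-chromen-4-one | C[Si](C)(C)c1oc2cc(OCOC)c(CC=C(C)C)c(OCOC)c2c(=O)c1-c1cc(CC=C(C)C)c(OCOC)c(OCOC)c1 | intermediate
19 | 3-[3,4-bis(methoxymethoxy)-5-(3-methylbut-2-en-1-yl)phenyl]-5,7-bis(methoxymethoxy)-6-(3-methylbut-2-en-1-yl)-4H-chromen-4-one | O=c1c(-c2cc(CC=C(C)C)c(OCOC)c(OCOC)c2)coc2cc(OCOC)c(CC=C(C)C)c(OCOC)c12 | intermediate
20 | isoangustone A | CC(C)=CCc1cc(-c2coc3cc(O)c(CC=C(C)C)c(O)c3c2=O)cc(O)c1O | target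

Total step count: 13
Longest linear sequence: 8 steps (steps 1–5 and 11–13; the ring B arm, steps 6–10 and 11–13, is equally long)

Steps most likely to fail

Step 11 (key annulation). The alkyne may insert in the reverse sense, which would lead into the 2-aryl-3-silyl flavone series. The alkynyl silyl group may be lost before insertion, followed by copper-mediated alkyne homocoupling. Metalation of the hindered 2,6-dioxygenated aldehyde may be slow, with decarbonylation competing. The fallback is the classical deoxybenzoin route; it sets out from 14 and 9 and comes back to the route at 19. Aldehyde 14 would be reduced with NaBH4 in MeOH to [3,4-bis(methoxymethoxy)-5-(3-methylbut-2-en-1-yl)phenyl]methanol F1. F1 would be converted with MeSO2Cl, Et3N and LiCl in THF into 5-(chloromethyl)-1,2-bis(methoxymethoxy)-3-(3-methylbut-2-en-1-yl)benzene F2, and this with Mg in THF at 0 °C into {[3,4-bis(methoxymethoxy)-5-(3-methylbut-2-en-1-yl)phenyl]methyl}magnesium chloride F3. Addition of F3 to 9, whose phenol is first deprotonated with NaH, should give the racemic carbinol 2-{2-[3,4-bis(methoxymethoxy)-5-(3-methylbut-2-en-1-yl)phenyl]-1-hydroxyethyl}-3,5-bis(methoxymethoxy)-4-(3-methylbut-2-en-1-yl)phenol F4. MnO2 in CH2Cl2 should oxidise the benzylic alcohol to the deoxybenzoin 2-[3,4-bis(methoxymethoxy)-5-(3-methylbut-2-en-1-yl)phenyl]-1-[2-hydroxy-4,6-bis(methoxymethoxy)-5-(3-methylbut-2-en-1-yl)phenyl]ethan-1-one F5. Heating F5 with Me2NCH(OMe)2 in toluene at 90 °C should give the enaminone (E)-2-[3,4-bis(methoxymethoxy)-5-(3-methylbut-2-en-1-yl)phenyl]-3-(dimethylamino)-1-[2-hydroxy-4,6-bis(methoxymethoxy)-5-(3-methylbut-2-en-1-yl)phenyl]prop-2-en-1-one F6 (either olefin geometry would serve). The phenol of F6 adds to the aminomethylene carbon and dimethylamine is lost, closing ring C to 19.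

Step 13 (global MOM removal). The freed phenols may cyclise onto the neighbouring prenyl olefins under acid (chroman formation), methanol or water may add to the olefins, or the ring B acetals may cleave incompletely. The fallback sets out from 19 and comes back at 20. It exchanges the acetals for silyl ethers under aprotic, amine-buffered conditions: Me3SiOTf and 2,2′-bipyridyl in MeCN at 0 °C should convert the four aryl MOM ethers into 3-[3,4-bis(trimethylsilyloxy)-5-(3-methylbut-2-en-1-yl)phenyl]-6-(3-methylbut-2-en-1-yl)-5,7-bis(trimethylsilyloxy)-4H-chromen-4-one F7. F7 is hydrolysed to 20 by adding water at neutral pH.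

Step 8 (Stille prenylation). The allyl unit may transfer through its γ-carbon to give the 1,1-dimethylallyl isomer, a palladium hydride may move the double bond into conjugation, or oxidative addition may be slow at the bromide next to a MOM ether. The fallback sets out from 12 and comes back at 17, replacing steps 8–10. It keeps the bromide through the homologation and prenylates by halogen–lithium exchange. The Ohira–Bestmann reaction of 12 would give 1-bromo-5-ethynyl-2,3-bis(methoxymethoxy)benzene F8. LiN(i-Pr)2 in THF at −78 °C, which leaves the C–Br bond alone, would give the lithium acetylide of F8 F9, and Me3SiCl would give {[3-bromo-4,5-bis(methoxymethoxy)phenyl]ethynyl}trimethylsilane F10. n-BuLi at −78 °C would then give {2,3-bis(methoxymethoxy)-5-[(trimethylsilyl)ethynyl]phenyl}lithium F11, and allylation with prenyl bromide 4 under CuBr·SMe2 catalysis, as in step 3, would give 17.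

Further compounds
F1 | step 11 | [3,4-bis(methoxymethoxy)-5-(3-methylbut-2-en-1-yl)phenyl]methanol | OCc1cc(CC=C(C)C)c(OCOC)c(OCOC)c1
F2 | step 11 | 5-(chloromethyl)-1,2-bis(methoxymethoxy)-3-(3-methylbut-2-en-1-yl)benzene | ClCc1cc(CC=C(C)C)c(OCOC)c(OCOC)c1
F3 | step 11 | {[3,4-bis(methoxymethoxy)-5-(3-methylbut-2-en-1-yl)phenyl]methyl}magnesium chloride | Cl[Mg]Cc1cc(CC=C(C)C)c(OCOC)c(OCOC)c1
F4 | step 11 | 2-{2-[3,4-bis(methoxymethoxy)-5-(3-methylbut-2-en-1-yl)phenyl]-1-hydroxyethyl}-3,5-bis(methoxymethoxy)-4-(3-methylbut-2-en-1-yl)phenol (racemic) | OC(Cc1cc(CC=C(C)C)c(OCOC)c(OCOC)c1)c1c(O)cc(OCOC)c(CC=C(C)C)c1OCOC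
F5 | step 11 | 2-[3,4-bis(methoxymethoxy)-5-(3-methylbut-2-en-1-yl)phenyl]-1-[2-hydroxy-4,6-bis(methoxymethoxy)-5-(3-methylbut-2-en-1-yl)phenyl]ethan-1-one | O=C(Cc1cc(CC=C(C)C)c(OCOC)c(OCOC)c1)c1c(O)cc(OCOC)c(CC=C(C)C)c1OCOC
F6 | step 11 | (E)-2-[3,4-bis(methoxymethoxy)-5-(3-methylbut-2-en-1-yl)phenyl]-3-(dimethylamino)-1-[2-hydroxy-4,6-bis(methoxymethoxy)-5-(3-methylbut-2-en-1-yl)phenyl]prop-2-en-1-one | CN(C)/C=C(\c1cc(CC=C(C)C)c(OCOC)c(OCOC)c1)C(=O)c1c(O)cc(OCOC)c(CC=C(C)C)c1OCOC
F7 | step 13 | 3-[3,4-bis(trimethylsilyloxy)-5-(3-methylbut-2-en-1-yl)phenyl]-6-(3-methylbut-2-en-1-yl)-5,7-bis(trimethylsilyloxy)-4H-chromen-4-one | CC(C)=CCc1cc(-c2coc3cc(O[Si](C)(C)C)c(CC=C(C)C)c(O[Si](C)(C)C)c3c2=O)cc(O[Si](C)(C)C)c1O[Si](C)(C)C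
F8 | step 8 | 1-bromo-5-ethynyl-2,3-bis(methoxymethoxy)benzene | C#Cc1cc(OCOC)c(OCOC)c(Br)c1
F9 | step 8 | lithium acetylide of F8 | [Li]C#Cc1cc(OCOC)c(OCOC)c(Br)c1
F10 | step 8 | {[3-bromo-4,5-bis(methoxymethoxy)phenyl]ethynyl}trimethylsilane | C[Si](C)(C)C#Cc1cc(OCOC)c(OCOC)c(Br)c1
F11 | step 8 | {2,3-bis(methoxymethoxy)-5-[(trimethylsilyl)ethynyl]phenyl}lithium | [Li]c1cc(C#C[Si](C)(C)C)cc(OCOC)c1OCOC
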